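**Plan**

- Retrosynthesis: the acetate and the two phenol O–H bonds are unmasked last (primary acetylation, O-benzyl hydrogenolysis). The C4–OH bond is traced to a C4 carboxyl (radical decarboxylative hydroxylation) and the C4–CH2Ar bond to an ester enolate benzylation, which leaves a 2-aryl-oxolane-4,4-diester.
- Enabling feature: in the oxolane O1–C2–C3–C4–C5, C2 bears a para-oxygenated aryl donor and lies 1,3 to the fully substituted C4 (a masked malonate carbon), while C5 is an unsubstituted CH2 flanked by O1 and C4. Cutting O1–C2 and C4–C5 therefore gives formaldehyde and a 2-aryl cyclopropane-1,1-diester whose C2–C4 bond is the one that opens.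
- The cyclopropane is cut at its two bonds to the malonate carbon into an (E)-cinnamaldehyde and dimethyl bromomalonate.
- Forward: enal, cyclopropane ring (step 2), oxolane ring by strain-release [3+2] annulation (step 5), decoration of C4, then the end-game on the C3 arm and the phenols.
- Stereochemistry: C3 comes from the aminocatalyst (step 2); C2 is set relative to C3 by Lewis acid equilibration of the benzylic ether (step 5); C4 is set by oxygen capture of a planar radical anti to the C3 arm (step 10).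

Key step: step 5

Remark: O-benzylvanillin (1) and 4-(benzyloxy)-3-methoxybenzyl alcohol (12) are taken as purchased (each is one routine step from vanillin). Ar = 4-(benzyloxy)-3-methoxyphenyl; oxolane locants follow the target ring throughout (O1, C2 aryl, C3 CH2O arm, C4, C5).

**Route**

Step 1
Reactants: 1 4-(benzyloxy)-3-methoxybenzaldehyde; 2 (triphenylphosphoranylidene)acetaldehyde
Product: 3 (E)-3-[4-(benzyloxy)-3-methoxyphenyl]prop-2-enal
Conditions: 2 (1.1 equiv), PhMe, 90 °C
Reagents that add atoms: none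
Why: Wittig olefination with the stabilised formyl ylide should give the (E)-enal, and keeping the ylide near one equivalent limits vinylogous over-homologation.

Step 2
Reactants: 3 (E)-3-[4-(benzyloxy)-3-methoxyphenyl]prop-2-enal; 4 dimethyl bromomalonate
Product: 5 dimethyl (2S,3R)-2-Ar-3-formylcyclopropane-1,1-dicarboxylate (aryl and formyl trans)
Conditions: (S)-α,α-diphenylprolinol trimethylsilyl ether (20 mol%), 2,6-lutidine (1.1 equiv), CH2Cl2, 0 °C → rt
Reagents that add atoms: none
Why: Aminocatalytic Michael-initiated ring closure (iminium then enamine activation): the Ph2C(OSiMe3) arm of the catalyst shields the Re face of the β-carbon of the E-iminium ion, so the bromomalonate should add to the Si face, and the resulting enamine displaces bromide (3-exo-tet) to set both centres with aryl trans to formyl.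

Step 3
Reactants: 5 dimethyl (2S,3R)-2-Ar-3-formylcyclopropane-1,1-dicarboxylate
Product: 6 dimethyl (2S,3R)-2-Ar-3-(hydroxymethyl)cyclopropane-1,1-dicarboxylate
Conditions: NaBH4, MeOH/THF, −20 °C; aq. NH4Cl
Reagents that add atoms: none
Why: Chemoselective borohydride reduction of the aldehyde beside the malonate esters, with low temperature, a buffered quench and immediate use in step 4 meant to keep the new alcohol from lactonising onto the cis ester.

Step 4
Reactants: 6 dimethyl (2S,3R)-2-Ar-3-(hydroxymethyl)cyclopropane-1,1-dicarboxylate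
Product: 7 dimethyl (2S,3R)-2-Ar-3-[(triisopropylsilyloxy)methyl]cyclopropane-1,1-dicarboxylate
Conditions: iPr3SiCl, imidazole, DMF, 0 °C → rt
Reagents that add atoms: chlorotriisopropylsilane, CC(C)[Si](Cl)(C(C)C)C(C)C
Why: Imidazole-promoted silylation of a primary alcohol; the triisopropylsilyl ether is chosen because it should ride through the Lewis acid, hot chloride, amide base and hydroxide of steps 5 to 9.

Step 5
Reactants: 7 dimethyl (2S,3R)-2-Ar-3-[(triisopropylsilyloxy)methyl]cyclopropane-1,1-dicarboxylate; 8 formaldehyde (charged as paraformaldehyde)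
Product: 10 dimethyl (2S,3R)-2-Ar-3-[(triisopropylsilyloxy)methyl]oxolane-4,4-dicarboxylate (2,3-trans), via 2,3-cis oxolane diester 9 (not isolated)
Conditions: (CH2O)n (5 equiv), Sn(OTf)2 (10 mol%), ClCH2CH2Cl, rt → 45 °C until the epimer ratio is constant
Reagents that add atoms: none
Why: Sn(OTf)2 (divalent tin) chelates the geminal diester and, with push from the para-benzyloxy group, heterolyses the C2–C4 bond of 7 to a benzylic cation/tin malonate ion pair; the oxygen of monomeric formaldehyde is alkylated at C2 (O1–C2) and the malonate carbon then adds to the O-alkyl oxocarbenium carbon (C4–C5). The closest known reaction is the Lewis acid-catalysed formal [3+2] annulation of 2-arylcyclopropane-1,1-diesters with aldehydes to 2-aryl tetrahydrofurans, here with the smallest aldehyde. The oxolane closes by an aldol-type 5-endo-trig attack of the exocyclic malonate enolate on the oxocarbenium ion (both atoms of the C5=O1 unit end up in the ring), the usual closure in these annulations. C2 is the only new stereocentre and is set under thermodynamic control by the untouched C3 centre: invertive opening of the trans cyclopropane leads first to the 2,3-cis ether 9, whose electron-rich benzylic C2–O1 bond should re-ionise under the Lewis acid until the aryl group sits trans to the C3 silyloxymethyl arm in 10. The step needs cleavage of C2–C4 rather than C3–C4 and survival of the C3 centre; the alkoxyaryl donor on C2 (C3 bears only a non-donating CH2OSi group) secures the first, and the absence of any ionisable or acidic bond at C3 the second.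

Step 6
Reactants: 10 dimethyl (2S,3R)-2-Ar-3-[(triisopropylsilyloxy)methyl]oxolane-4,4-dicarboxylate
Product: 11 methyl (2S,3R,4RS)-2-Ar-3-[(triisopropylsilyloxy)methyl]oxolane-4-carboxylate (C4 epimers)
Conditions: LiCl, H2O, DMSO, 150 °C
Reagents that add atoms: none
Why: Krapcho demethoxycarbonylation (chloride SN2 at one ester methyl, loss of CO2, protonation of the ester enolate); the C4 epimer mixture is of no consequence because C4 is deprotonated in step 8.

Step 7
Reactants: 12 [4-(benzyloxy)-3-methoxyphenyl]methanol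
Product: 13 1-(benzyloxy)-4-(bromomethyl)-2-methoxybenzene
Conditions: PBr3, Et2O, 0 °C; used crude
Reagents that add atoms: phosphorus tribromide, BrP(Br)Br
Why: Standard conversion of an electron-rich benzylic alcohol into its bromide through the phosphite ester and bromide displacement.

Step 8
Reactants: 11 methyl (2S,3R,4RS)-2-Ar-3-[(triisopropylsilyloxy)methyl]oxolane-4-carboxylate; 13 1-(benzyloxy)-4-(bromomethyl)-2-methoxybenzene
Product: 14 methyl (2S,3R,4RS)-2-Ar-4-[4-(benzyloxy)-3-methoxybenzyl]-3-[(triisopropylsilyloxy)methyl]oxolane-4-carboxylate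
Conditions: LiN(iPr)2, THF, −78 °C; then 13, −78 → −30 °C
Reagents that add atoms: none
Why: Ester enolate alkylation (SN2) with a reactive benzylic bromide forms the C4–CH2Ar bond; at −78 °C expulsion of the ring oxygen should not compete because the endocyclic C5–O1 bond is poorly aligned with the enolate π-system, and the C4 configuration (benzyl expected mainly anti to the C3 arm) is erased in step 10.

Step 9
Reactants: 14 methyl (2S,3R,4RS)-2-Ar-4-[4-(benzyloxy)-3-methoxybenzyl]-3-[(triisopropylsilyloxy)methyl]oxolane-4-carboxylate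
Product: 15 (2S,3R,4RS)-2-Ar-4-[4-(benzyloxy)-3-methoxybenzyl]-3-[(triisopropylsilyloxy)methyl]oxolane-4-carboxylic acid
Conditions: LiOH, THF/MeOH/H2O, 60 °C; then aq. HCl to pH 3, 0 °C
Reagents that add atoms: lithium hydroxide (LiOH), [Li+].[OH-]
Why: Saponification of the neopentyl-type methyl ester with excess hydroxide; benzyl ethers, the oxolane and the triisopropylsilyl ether are stable to aqueous base.

Step 10
Reactants: 15 (2S,3R,4RS)-2-Ar-4-[4-(benzyloxy)-3-methoxybenzyl]-3-[(triisopropylsilyloxy)methyl]oxolane-4-carboxylic acid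
Product: 19 (2S,3R,4S)-2-Ar-4-[4-(benzyloxy)-3-methoxybenzyl]-3-[(triisopropylsilyloxy)methyl]oxolan-4-ol, via acid chloride 16 (not isolated), via thiohydroxamate ester 17 (not isolated), via C4 hydroperoxide 18 (not isolated)
Conditions: Me2C=C(Cl)NMe2, CH2Cl2, 0 °C → rt; 1-hydroxypyridine-2(1H)-thione, Et3N, cat. DMAP, dark; then O2 (saturated), t-BuSH, PhMe, hν (tungsten lamp), 0 °C; then PPh3
Reagents that add atoms: oxygen, O=O
Why: Barton decarboxylative hydroxylation: the thiohydroxamate ester fragments in a radical chain to the planar tertiary C4 radical common to both C4 epimers, oxygen should be captured on the face anti to the adjacent C3 silyloxymethyl arm (OH trans to it, benzyl cis, 4S), and the peroxyl radical is reduced by the thiol and the hydroperoxide by PPh3.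

Step 11
Reactants: 19 (2S,3R,4S)-2-Ar-4-[4-(benzyloxy)-3-methoxybenzyl]-3-[(triisopropylsilyloxy)methyl]oxolan-4-ol
Product: 20 (2S,3R,4S)-2-Ar-4-[4-(benzyloxy)-3-methoxybenzyl]-3-(hydroxymethyl)oxolan-4-ol (O,O'-dibenzylolivil)
Conditions: Bu4NF, THF, 0 °C → rt
Reagents that add atoms: none
Why: Fluoride-driven desilylation frees the primary alcohol without touching the ethers or the tertiary alcohol.

Step 12
Reactants: 20 (2S,3R,4S)-2-Ar-4-[4-(benzyloxy)-3-methoxybenzyl]-3-(hydroxymethyl)oxolan-4-ol
Product: 21 [(2S,3R,4S)-2-Ar-4-[4-(benzyloxy)-3-methoxybenzyl]-4-hydroxyoxolan-3-yl]methyl acetate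
Conditions: Ac2O, pyridine, CH2Cl2, 0 °C → rt (no DMAP)
Reagents that add atoms: acetic anhydride, CC(=O)OC(C)=O
Why: Acylation without a nucleophilic catalyst should discriminate the primary from the hindered tertiary hydroxyl, the phenols being masked as benzyl ethers.

Step 13
Reactants: 21 [(2S,3R,4S)-2-Ar-4-[4-(benzyloxy)-3-methoxybenzyl]-4-hydroxyoxolan-3-yl]methyl acetate
Product: 22 olivil monoacetate, [(2S,3R,4S)-4-hydroxy-2-(4-hydroxy-3-methoxyphenyl)-4-(4-hydroxy-3-methoxybenzyl)oxolan-3-yl]methyl acetate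
Conditions: H2 (1 atm), Pd/C, EtOAc, rt, stopped after uptake of two equivalents
Reagents that add atoms: none
Why: Hydrogenolysis of the two aryl benzyl ethers over Pd/C in a neutral aprotic solvent is much faster than cleavage of the cyclic benzylic C2–O1 ether, so both phenols should be freed with acetate and tertiary alcohol intact.

**Compound list**

1 | 4-(benzyloxy)-3-methoxybenzaldehyde | COc1cc(C=O)ccc1OCc1ccccc1 | starting material
2 | (triphenylphosphoranylidene)acetaldehyde | O=CC=P(c1ccccc1)(c1ccccc1)c1ccccc1 | starting material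
3 | (E)-3-[4-(benzyloxy)-3-methoxyphenyl]prop-2-enal | COc1cc(/C=C/C=O)ccc1OCc1ccccc1 | intermediate
4 | dimethyl bromomalonate | COC(=O)C(Br)C(=O)OC | starting material
5 | dimethyl (2S,3R)-2-[4-(benzyloxy)-3-methoxyphenyl]-3-formylcyclopropane-1,1-dicarboxylate | COC(=O)C1(C(=O)OC)[C@H](c2ccc(OCc3ccccc3)c(OC)c2)[C@H]1C=O | intermediate
6 | dimethyl (2S,3R)-2-[4-(benzyloxy)-3-methoxyphenyl]-3-(hydroxymethyl)cyclopropane-1,1-dicarboxylate | COC(=O)C1(C(=O)OC)[C@H](c2ccc(OCc3ccccc3)c(OC)c2)[C@H]1CO | intermediate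
7 | dimethyl (2S,3R)-2-[4-(benzyloxy)-3-methoxyphenyl]-3-[(triisopropylsilyloxy)methyl]cyclopropane-1,1-dicarboxylate | COC(=O)C1(C(=O)OC)[C@H](c2ccc(OCc3ccccc3)c(OC)c2)[C@H]1CO[Si](C(C)C)(C(C)C)C(C)C | intermediate
8 | formaldehyde (charged as paraformaldehyde) | C=O | starting material
9 | dimethyl (2R,3R)-2-[4-(benzyloxy)-3-methoxyphenyl]-3-[(triisopropylsilyloxy)methyl]oxolane-4,4-dicarboxylate (2,3-cis) | COC(=O)C1(C(=O)OC)CO[C@@H](c2ccc(OCc3ccccc3)c(OC)c2)[C@H]1CO[Si](C(C)C)(C(C)C)C(C)C | intermediate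
10 | dimethyl (2S,3R)-2-[4-(benzyloxy)-3-methoxyphenyl]-3-[(triisopropylsilyloxy)methyl]oxolane-4,4-dicarboxylate (2,3-trans) | COC(=O)C1(C(=O)OC)CO[C@H](c2ccc(OCc3ccccc3)c(OC)c2)[C@H]1CO[Si](C(C)C)(C(C)C)C(C)C | intermediate
11 | methyl (2S,3R,4RS)-2-[4-(benzyloxy)-3-methoxyphenyl]-3-[(triisopropylsilyloxy)methyl]oxolane-4-carboxylate | COC(=O)C1CO[C@H](c2ccc(OCc3ccccc3)c(OC)c2)[C@H]1CO[Si](C(C)C)(C(C)C)C(C)C | intermediate
12 | [4-(benzyloxy)-3-methoxyphenyl]methanol | COc1cc(CO)ccc1OCc1ccccc1 | starting material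
13 | 1-(benzyloxy)-4-(bromomethyl)-2-methoxybenzene | COc1cc(CBr)ccc1OCc1ccccc1 | intermediate
14 | methyl (2S,3R,4RS)-2-[4-(benzyloxy)-3-methoxyphenyl]-4-[4-(benzyloxy)-3-methoxybenzyl]-3-[(triisopropylsilyloxy)methyl]oxolane-4-carboxylate | COC(=O)C1(Cc2ccc(OCc3ccccc3)c(OC)c2)CO[C@H](c2ccc(OCc3ccccc3)c(OC)c2)[C@H]1CO[Si](C(C)C)(C(C)C)C(C)C | intermediate
15 | (2S,3R,4RS)-2-[4-(benzyloxy)-3-methoxyphenyl]-4-[4-(benzyloxy)-3-methoxybenzyl]-3-[(triisopropylsilyloxy)methyl]oxolane-4-carboxylic acid | OC(=O)C1(Cc2ccc(OCc3ccccc3)c(OC)c2)CO[C@H](c2ccc(OCc3ccccc3)c(OC)c2)[C@H]1CO[Si](C(C)C)(C(C)C)C(C)C | intermediate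
16 | acid chloride of 15 | ClC(=O)C1(Cc2ccc(OCc3ccccc3)c(OC)c2)CO[C@H](c2ccc(OCc3ccccc3)c(OC)c2)[C@H]1CO[Si](C(C)C)(C(C)C)C(C)C | intermediate
17 | 2-thioxopyridin-1(2H)-yl ester of 15 (O-acyl thiohydroxamate) | S=C1C=CC=CN1OC(=O)C1(Cc2ccc(OCc3ccccc3)c(OC)c2)CO[C@H](c2ccc(OCc3ccccc3)c(OC)c2)[C@H]1CO[Si](C(C)C)(C(C)C)C(C)C | intermediate
18 | (2S,3R,4S)-2-[4-(benzyloxy)-3-methoxyphenyl]-4-[4-(benzyloxy)-3-methoxybenzyl]-4-hydroperoxy-3-[(triisopropylsilyloxy)methyl]oxolane | COc1cc(C[C@@]2(OO)CO[C@H](c3ccc(OCc4ccccc4)c(OC)c3)[C@H]2CO[Si](C(C)C)(C(C)C)C(C)C)ccc1OCc1ccccc1 | intermediate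
19 | (2S,3R,4S)-2-[4-(benzyloxy)-3-methoxyphenyl]-4-[4-(benzyloxy)-3-methoxybenzyl]-3-[(triisopropylsilyloxy)methyl]oxolan-4-ol | COc1cc(C[C@@]2(O)CO[C@H](c3ccc(OCc4ccccc4)c(OC)c3)[C@H]2CO[Si](C(C)C)(C(C)C)C(C)C)ccc1OCc1ccccc1 | intermediate
20 | (2S,3R,4S)-2-[4-(benzyloxy)-3-methoxyphenyl]-4-[4-(benzyloxy)-3-methoxybenzyl]-3-(hydroxymethyl)oxolan-4-ol | COc1cc(C[C@@]2(O)CO[C@H](c3ccc(OCc4ccccc4)c(OC)c3)[C@H]2CO)ccc1OCc1ccccc1 | intermediate
21 | [(2S,3R,4S)-2-[4-(benzyloxy)-3-methoxyphenyl]-4-[4-(benzyloxy)-3-methoxybenzyl]-4-hydroxyoxolan-3-yl]methyl acetate | COc1cc(C[C@@]2(O)CO[C@H](c3ccc(OCc4ccccc4)c(OC)c3)[C@H]2COC(C)=O)ccc1OCc1ccccc1 | intermediate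
22 | olivil monoacetate | COc1cc(C[C@@]2(O)CO[C@H](c3ccc(O)c(OC)c3)[C@H]2COC(C)=O)ccc1O | target

**Step count and risks**

Total steps: 13. Longest linear sequence: 12 steps (steps 1 to 6 and 8 to 13); step 7 is a one-step branch.

Step 5 (annulation). Equilibration of the benzylic ether may stall before the kinetically formed cis epimer has drained to the trans ether. The ring-opened zwitterion may also lose the C3 proton to a styrenyl malonate, and formaldehyde under the Lewis acid may hydroxymethylate the electron-rich arene or insert twice. The fallback sets out from 7 and comes back at 10 by a stepwise, known sequence. Lewis acid-catalysed methanolysis of the cyclopropane (cat. Sc(OTf)3, MeOH/CH2Cl2) should give the γ-methoxy malonate F1. Hydroxymethylation of its malonate carbon with aqueous formaldehyde and K2CO3 should give the hydroxymethyl malonate F2. A catalytic strong acid (TfOH or BF3·OEt2, CH2Cl2, 0 °C) then ionises the benzylic methyl ether and the primary hydroxyl captures the cation (SN1 cycloetherification, trans favoured kinetically and thermodynamically) to give 10.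

Step 10 (decarboxylative hydroxylation). Facial selectivity in the capture of the planar C4 radical by the small oxygen molecule may be poor, and hydrogen transfer from the thiol may compete (reductive decarboxylation). The fallback sets out from 11 and comes back at 19, replacing the radical by an alkene. Mild saponification of 11 gives the carboxylic acid F3. Its dianion (LiN(iPr)2, 2.2 equiv) adds to aldehyde 1 to give the β-hydroxy acid F4. Decarboxylative dehydration with DMF dineopentyl acetal gives the benzylidene oxolane F5. Dimethyldioxirane should epoxidise the exocyclic alkene anti to the C3 arm to give the spiro-epoxide F6. LiAlH4 then delivers hydride to the benzylic oxirane carbon and releases the tertiary alcohol 19.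

Step 9 (ester hydrolysis). Hydroxide attack at the neopentyl-type ester carbonyl may be too slow, and forcing it may erode the silyl ether. The fallback sets out from 11 and comes back at 15, moving the cleavage away from the hindered acyl carbon. Transesterification of 11 with allyl alcohol (cat. Ti(OiPr)4) gives the allyl ester F7. Enolate benzylation with 13 as in step 8 gives the benzylated allyl ester F8. Deallylation with Pd(PPh3)4 (zerovalent palladium) and morpholine, which attacks the allyl group and not the carbonyl, gives 15.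

**Further compounds**

F1 | step 5 | dimethyl 2-{(1RS,2R)-1-[4-(benzyloxy)-3-methoxyphenyl]-1-methoxy-3-(triisopropylsilyloxy)propan-2-yl}propanedioate | COC(=O)C(C(=O)OC)[C@H](CO[Si](C(C)C)(C(C)C)C(C)C)C(OC)c1ccc(OCc2ccccc2)c(OC)c1
F2 | step 5 | dimethyl 2-(hydroxymethyl)-2-{(1RS,2R)-1-[4-(benzyloxy)-3-methoxyphenyl]-1-methoxy-3-(triisopropylsilyloxy)propan-2-yl}propanedioate | COC(=O)C(CO)(C(=O)OC)[C@H](CO[Si](C(C)C)(C(C)C)C(C)C)C(OC)c1ccc(OCc2ccccc2)c(OC)c1
F3 | step 10 | (2S,3R,4RS)-2-[4-(benzyloxy)-3-methoxyphenyl]-3-[(triisopropylsilyloxy)methyl]oxolane-4-carboxylic acid | OC(=O)C1CO[C@H](c2ccc(OCc3ccccc3)c(OC)c2)[C@H]1CO[Si](C(C)C)(C(C)C)C(C)C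
F4 | step 10 | (2S,3R,4RS)-2-[4-(benzyloxy)-3-methoxyphenyl]-4-{[4-(benzyloxy)-3-methoxyphenyl](hydroxy)methyl}-3-[(triisopropylsilyloxy)methyl]oxolane-4-carboxylic acid | OC(=O)C1(C(O)c2ccc(OCc3ccccc3)c(OC)c2)CO[C@H](c2ccc(OCc3ccccc3)c(OC)c2)[C@H]1CO[Si](C(C)C)(C(C)C)C(C)C
F5 | step 10 | (2S,3R)-2-[4-(benzyloxy)-3-methoxyphenyl]-4-[4-(benzyloxy)-3-methoxybenzylidene]-3-[(triisopropylsilyloxy)methyl]oxolane (alkene isomers) | COc1cc(C=C2CO[C@H](c3ccc(OCc4ccccc4)c(OC)c3)[C@H]2CO[Si](C(C)C)(C(C)C)C(C)C)ccc1OCc1ccccc1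
F6 | step 10 | spiro-epoxide of F5, oxirane oxygen on C4 trans to the C3 arm (4S), benzylic oxirane carbon unassigned | COc1cc(C3O[C@@]32CO[C@H](c4ccc(OCc5ccccc5)c(OC)c4)[C@H]2CO[Si](C(C)C)(C(C)C)C(C)C)ccc1OCc1ccccc1
F7 | step 9 | prop-2-en-1-yl (2S,3R,4RS)-2-[4-(benzyloxy)-3-methoxyphenyl]-3-[(triisopropylsilyloxy)methyl]oxolane-4-carboxylate | C=CCOC(=O)C1CO[C@H](c2ccc(OCc3ccccc3)c(OC)c2)[C@H]1CO[Si](C(C)C)(C(C)C)C(C)C
F8 | step 9 | prop-2-en-1-yl (2S,3R,4RS)-2-[4-(benzyloxy)-3-methoxyphenyl]-4-[4-(benzyloxy)-3-methoxybenzyl]-3-[(triisopropylsilyloxy)methyl]oxolane-4-carboxylate | C=CCOC(=O)C1(Cc2ccc(OCc3ccccc3)c(OC)c2)CO[C@H](c2ccc(OCc3ccccc3)c(OC)c2)[C@H]1CO[Si](C(C)C)(C(C)C)C(C)C
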